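## Structural features

The target is a dispiro compound: two 3‑alkyl‑4‑bromofuran‑2(5H)‑one rings are spiro‑joined through their C5 atoms to two adjacent carbons of a cyclobutane (ring C: C5A, C5B, C6A, C6B). Ring A carries butyl at C3A; ring B carries the (R)‑1‑acetoxybutyl group at C3B. C6A and C6B are CHBr carbons, so all four atoms of ring C are stereocentres: two vicinal oxygen‑bearing quaternary spiro carbons next to two vicinal secondary bromides. The arrangement is anti throughout (O1A anti to O1B, the two ring bromines anti, each bromine anti to the lactone oxygen on the neighbouring spiro carbon). This gives a C2‑like core, C5A (S), C5B (S), C6A (R), C6B (R), whose only link to the fifth stereocentre, C1′ (R), runs through the sp2 carbon C3B. Fragile points are the secondary cyclobutyl bromides β to lactone oxygens (elimination, ionisation), the two vinyl bromides that are vinylogous to lactone carbonyls (addition–elimination), the allylic acetate and the strained ring. The real difficulty is to set two vicinal quaternary C–O centres on a four‑membered ring in a defined relation to two bromides, and to fix the absolute sense of that core against the remote C1′. The key step exploits the fact that ring C reduces to a C5A≡C5B alkyne flanked by two bromoalkenyl arms (C4=C3, with C2 cis to C5 in each) plus a two‑carbon C6A–C6B unit at the ketene oxidation level.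

## Logic of the disconnections

27 to 26. The O1B–C5B and C6B–Br bonds are cut together, because they are anti to each other across one ring bond, which is the signature of a bromolactonisation. This removes ring B and two stereocentres. The forward step must put Br+ on the face of the ring alkene away from the bromine on C6A and close the arm B carboxyl 5‑exo at the tertiary carbon.

26 to 25. The O1A–C5A bond is cut with allylic transposition: the double bond goes back to C5A=C5B and a bromide returns to C6B. This removes ring A and the first quaternary centre and leaves a 3,4‑dibromocyclobutene whose two bromides are related by the pseudo‑C2 axis. The forward step must ionise one allylic bromide only and close on the tertiary terminus anti to the bromide that stays.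

25 to 23 to 22. C2A and C2B are taken back from acids to silyl‑protected primary alcohols, because free acids would not pass the hydride reduction or the cycloaddition. The forward steps must unmask and oxidise two allylic alcohols beside two allylic bromides.

22 to 21 to 20. The two C–Br bonds are traced to C–O bonds of a trans‑diol and then to the two carbonyls of an ene‑dione. Both ring CHBr centres then come from one catalyst‑controlled reduction and a double inversion. The forward steps must deliver the (S,S)‑diol and substitute without ionisation.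

20 to 19. The second carbonyl is traced to the CCl2 group, which is the form in which a ketene cycloaddition delivers it.

19 to 16 and 18 (18 made from 17). The C5A–C6A and C5B–C6B bonds are cut, opening ring C to an alkyne and a ketene. This is the largest simplification in the plan: an acyclic dienyne with one stereocentre remains. The forward step must pick the alkyne over two alkenes and three oxygen functions.

16 to 15 to 14 to 13. Only protecting groups change. Silyl ethers on the primary alcohols and an acetate on C1′ are what the cycloaddition and the later acid unmasking tolerate. The acetal that steers the geometry of arm A is no longer needed and is removed.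

13 to 7 and 12. The sp–sp2 bond C5A–C4A is cut. The forward coupling must use the C–I bond of 12 and leave three C–Br bonds alone.

12 to 10 to 9 to 8. The C–I bond is traced to one of two geminal bromines, and C3A=C4A to a ketone. The forward exchange must discriminate the two bromines; a chelating acetal on the CH2O group is put there for that purpose.

7 to 6 to 5. The triple bond is cut between C5B and C5A (one‑carbon homologation of a masked aldehyde). C5B and C2B are then tied in a butenolide ring, which fixes the arm B alkene geometry by construction.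

5 to 4 to 3 to 1 and 2. The C3B–C1′ bond is cut to a vinyl bromide and an aldehyde. C1′ is set afterwards by catalyst‑controlled reduction of the ketone.

## Other disconnections considered

Alternative 1: The cut is at C4A–C5A and C4B–C5B. Ring C is taken intact from 3,4‑bis(tributylstannyl)cyclobut‑3‑ene‑1,2‑dione A2, and the arms arrive as hex‑1‑ynyllithium A3 and the lithium acetylide A4 of silyl‑protected (R)‑hex‑1‑yn‑3‑ol, added in turn in one flask to give the trans‑diol A1.
- In its favour: the union is convergent and puts both tertiary C–O bonds at C5A and C5B in place at once.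
- Against it here: the dilithium trans‑diolate of a cyclobutene is set up for charge‑accelerated conrotatory ring opening, so A1 would have to be trapped cold. The second acetylide must add anti to the first, and nothing relates the sense of the C5A/C5B pair to the stereocentre of A4, so two diastereomeric trans‑diols are to be expected. From A1, each alkynyl carbinol still needs an anti bromo‑carbonylation to become a 4‑bromobutenolide. C6A and C6B need destannylation and anti addition of bromine, in which bromide would have to open the bromonium ion beside the bulkier bromoalkenyl substituent. Tin is used stoichiometrically.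
- Comparison: structurally it forms the arm‑to‑ring bonds and keeps ring C, where the chosen plan forms the C5–C6 bonds and keeps the arm‑to‑alkyne bonds. Mechanistically it is two polar 1,2‑additions creating two stereocentres with partial control, against a cycloaddition creating none. In step economy it is better up to the carbon skeleton. It is equal or better in that the C5–O bonds need no allylic manoeuvre. It is worse afterwards, since all four bromines and both lactone carbonyls are still missing.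

Alternative 2: The cut is at C4B–Br, C3B–C1′ and O1B–C2B. Ring B is assembled last from the γ‑hydroxy ynoate A6 (rings A and C complete), butanal 2 and bromide. MgBr2 adds bromide to C4B, the magnesium allenolate adds through C3B to 2, and the C5B alkoxide closes on the ester to give the deacetyl compound A5; acetylation ends the route.
- In its favour: three bonds form in one operation. The geometry of the tetrasubstituted bromoalkene needs no separate control, because only the isomer with C2B cis to C5B can lactonise and reversible bromide addition can feed it. On this point the alternative is better than the chosen plan, which needs a ring template and a chelate for the same purpose. Arm B also needs no change of oxidation level, which is equal or better.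
- Against it here: it solves ring B only. Ring C with its four stereocentres must already exist in A6. The tertiary propargylic alcohol at C5B would have to come from 1,2‑addition of an alkynyl ester nucleophile to a four‑membered ketone that carries an α‑bromine and an α‑spirolactone, where ring contraction and loss of HBr compete. C1′ is formed under the influence of a distant core, so weak diastereocontrol is expected. A Lewis acid with bromide beside the ring bromides invites epimerisation.
- Comparison: it is a late‑stage tactic for one ring, not a plan for the cyclobutane. Its cascade creates one stereocentre with weak control, where the chosen key step creates none. Locally it is shorter, but the total depends on an unsolved route to A6.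

Alternative 3: The cut is at C5A–C5B. Irradiation of the 6‑alkynyl‑3‑silyloxy‑2‑pyranone A8 closes C3 onto C6 in a disrotatory 4π process to give the cyclobutene‑fused β‑lactone A7.
- In its favour: the quaternary–quaternary bond and ring C form in one step from a flat precursor. The cis ring fusion is fixed by orbital symmetry, so the oxygen on C5A and the carbonyl carbon on C5B (the future C4B) are cis and O1A/O1B are anti without any reagent control. On the certainty of the C5A/C5B relative configuration the alternative is better than the chosen plan. The C6A=C6B alkene is ready for bromine, and the step count to ring C is equal or lower.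
- Against it here: A7 would be racemic, which becomes a diastereomer problem once C1′ is present. Bicyclic β‑lactones of this type revert thermally and lose CO2 on over‑irradiation, and the conjugated alkyne may divert the excited state. The β‑lactone carbonyl must become C4B by C–C bond formation, ring A must be built from the hexynyl group by anti bromo‑carbonylation, and ring B from nothing. Dibromination needs bromide to attack from the concave face.
- Comparison: it is shorter to ring C but longer and less precedented afterwards. The chosen plan brings every carbon and both C4 bromines in before ring C forms and places the stereocontrol in a catalyst‑controlled reduction.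

Key step: step 13

Remark: both orientations of the ketene addition are taken to be acceptable; 19 is drawn with the carbonyl on the ring carbon next to the one that carries the butyl arm.

## Route

Step 1
Reactants: 1 3,4‑dibromofuran‑2(5H)‑one; 2 butanal
Product: 3 (±)‑3‑bromo‑4‑(1‑hydroxybutyl)furan‑2(5H)‑one
Conditions: CrCl2 (4 equiv), NiCl2 (2 mol%), DMF, rt
Reagents that add atoms: none
Why: Nozaki–Hiyama–Kishi coupling: zerovalent nickel inserts into the more electrophilic β C–Br bond (C4, the position that also reacts first in palladium couplings of 1), and the non‑basic alkenylchromium adds to the aldehyde while the lactone and the α C–Br bond stay intact. The carbinol is formed racemic and is corrected in steps 2 and 3.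

Step 2
Reactants: 3 (±)‑3‑bromo‑4‑(1‑hydroxybutyl)furan‑2(5H)‑one
Product: 4 3‑bromo‑4‑butanoylfuran‑2(5H)‑one
Conditions: Dess–Martin periodinane, CH2Cl2, 0 °C → rt
Reagents that add atoms: none
Why: Dess–Martin oxidation of a secondary allylic alcohol under neutral conditions, which avoids enolisation towards the γ‑CH2 of the butenolide.

Step 3
Reactants: 4 3‑bromo‑4‑butanoylfuran‑2(5H)‑one
Product: 5 3‑bromo‑4‑[(1R)‑1‑hydroxybutyl]furan‑2(5H)‑one
Conditions: (S)‑Me‑CBS [(3aS)‑1‑methyl‑3,3‑diphenyltetrahydro‑1H,3H‑pyrrolo[1,2‑c][1,3,2]oxazaborole] (0.2 equiv), catecholborane, toluene, −78 °C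
Reagents that add atoms: none
Why: Corey–Bakshi–Shibata reduction: the tetrasubstituted alkenyl group is the large substituent and propyl the small one, so the (S)‑catalyst should deliver hydride in the sense that gives the (R)‑carbinol, as for aryl alkyl ketones. Catecholborane at low temperature avoids conjugate reduction.

Step 4
Reactants: 5 3‑bromo‑4‑[(1R)‑1‑hydroxybutyl]furan‑2(5H)‑one
Product: 6 3‑bromo‑4‑[(1R)‑1‑hydroxybutyl]‑2,5‑dihydrofuran‑2‑ol
Conditions: iBu2AlH (2.2 equiv), CH2Cl2, −78 °C; aq. potassium sodium tartrate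
Reagents that add atoms: none
Why: Partial reduction of a lactone to the lactol with diisobutylaluminium hydride; the first equivalent is consumed by the free hydroxyl, and the neutral tartrate work‑up is chosen to avoid acid‑promoted dehydration to a furan.

Step 5
Reactants: 6 3‑bromo‑4‑[(1R)‑1‑hydroxybutyl]‑2,5‑dihydrofuran‑2‑ol
Product: 7 (2Z)‑3‑bromo‑2‑[(1R)‑1‑hydroxybutyl]pent‑2‑en‑4‑yn‑1‑ol
Conditions: dimethyl (1‑diazo‑2‑oxopropyl)phosphonate, K2CO3, MeOH, 0 °C → rt
Reagents that add atoms: dimethyl (1‑diazo‑2‑oxopropyl)phosphonate, CC(=O)C(=[N+]=[N-])P(=O)(OC)OC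
Why: Seyferth–Gilbert homologation with the Ohira–Bestmann reagent on the open hydroxy‑enal form of the lactol: the aldehyde carbon becomes C5B and the new carbon C5A. Because C5B and the CH2OH carbon were held cis in the ring, the alkyne is delivered cis to CH2OH and the bromine cis to C1′.

Step 6
Reactants: 8 1‑hydroxyhexan‑2‑one
Product: 9 1‑(methoxymethoxy)hexan‑2‑one
Conditions: MOMCl, iPr2NEt, CH2Cl2, 0 °C → rt
Reagents that add atoms: chloromethyl methyl ether, COCCl
Why: Standard acetal protection; the methoxymethyl group is chosen because its two oxygens can chelate lithium in step 8.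

Step 7
Reactants: 9 1‑(methoxymethoxy)hexan‑2‑one
Product: 10 1,1‑dibromo‑2‑[(methoxymethoxy)methyl]hex‑1‑ene
Conditions: CBr4, PPh3, Et3N, CH2Cl2, 0 → 40 °C
Reagents that add atoms: carbon tetrabromide, BrC(Br)(Br)Br
Why: Ramirez dibromo‑olefination (Wittig reaction of the dibromomethylene ylide); α‑alkoxy ketones are electrophilic enough, and no geometry arises because the two bromines are identical.

Step 8
Reactants: 10 1,1‑dibromo‑2‑[(methoxymethoxy)methyl]hex‑1‑ene
Product: 12 (1Z)‑1‑bromo‑1‑iodo‑2‑[(methoxymethoxy)methyl]hex‑1‑ene, via α‑bromoalkenyllithium 11 (not isolated)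
Conditions: n‑BuLi (0.95 equiv), THF–Et2O, −105 °C; then I2, −105 → −78 °C
Reagents that add atoms: iodine, II
Why: Alkoxy‑directed bromine–lithium exchange of a 1,1‑dibromoalkene: pre‑coordination of butyllithium to the acetal and the five‑membered O→Li chelate in 11 both favour exchange of the bromine cis to CH2OMOM, and the slight deficit of butyllithium lets any wrong carbenoid equilibrate through exchange with remaining 10. Iodinolysis of the configurationally stable alkenyllithium proceeds with retention, so iodine ends cis to CH2OMOM and bromine cis to butyl.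

Step 9
Reactants: 7 (2Z)‑3‑bromo‑2‑[(1R)‑1‑hydroxybutyl]pent‑2‑en‑4‑yn‑1‑ol; 12 (1Z)‑1‑bromo‑1‑iodo‑2‑[(methoxymethoxy)methyl]hex‑1‑ene
Product: 13 (2Z,6E)‑3,6‑dibromo‑7‑butyl‑2‑[(1R)‑1‑hydroxybutyl]‑8‑(methoxymethoxy)octa‑2,6‑dien‑4‑yn‑1‑ol
Conditions: Pd(PPh3)4 (5 mol%), CuI (10 mol%), iPr2NH, THF, rt, no O2
Reagents that add atoms: none
Why: Sonogashira coupling: zerovalent palladium inserts into the C–I bond far faster than into any of the C–Br bonds, so the geminal bromine of 12 and the bromine of 7 persist and both alkene geometries are carried over unchanged.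

Step 10
Reactants: 13 (2Z,6E)‑3,6‑dibromo‑7‑butyl‑2‑[(1R)‑1‑hydroxybutyl]‑8‑(methoxymethoxy)octa‑2,6‑dien‑4‑yn‑1‑ol
Product: 14 (2Z,6E)‑3,6‑dibromo‑7‑butyl‑2‑[(1R)‑1‑hydroxybutyl]octa‑2,6‑dien‑4‑yne‑1,8‑diol
Conditions: conc. HCl (cat.), MeOH, 40 °C
Reagents that add atoms: none
Why: Acid‑catalysed acetal exchange removes the methoxymethyl group; the allylic hydroxyls sit on bromine‑ and alkyne‑substituted alkenes and should not ionise under these conditions.

Step 11
Reactants: 14 (2Z,6E)‑3,6‑dibromo‑7‑butyl‑2‑[(1R)‑1‑hydroxybutyl]octa‑2,6‑dien‑4‑yne‑1,8‑diol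
Product: 15 (2Z,6E)‑3,6‑dibromo‑7‑butyl‑1,8‑bis[(tert‑butyldimethylsilyl)oxy]‑2‑[(1R)‑1‑hydroxybutyl]octa‑2,6‑dien‑4‑yne
Conditions: TBSCl (2.2 equiv), imidazole, CH2Cl2, 0 °C
Reagents that add atoms: tert‑butyldimethylsilyl chloride, CC(C)(C)[Si](C)(C)Cl
Why: Selective silylation of the two primary allylic alcohols; the secondary C1′ hydroxyl, flanked by a tetrasubstituted alkene and a propyl group, reacts much more slowly.

Step 12
Reactants: 15 (2Z,6E)‑3,6‑dibromo‑7‑butyl‑1,8‑bis[(tert‑butyldimethylsilyl)oxy]‑2‑[(1R)‑1‑hydroxybutyl]octa‑2,6‑dien‑4‑yne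
Product: 16 (2Z,6E)‑2‑[(1R)‑1‑acetoxybutyl]‑3,6‑dibromo‑7‑butyl‑1,8‑bis[(tert‑butyldimethylsilyl)oxy]octa‑2,6‑dien‑4‑yne
Conditions: Ac2O, pyridine, 4‑(dimethylamino)pyridine (cat.), CH2Cl2, rt
Reagents that add atoms: acetic anhydride, CC(=O)OC(C)=O
Why: Nucleophile‑catalysed acylation of the remaining secondary alcohol; the C1′–O bond is not touched, so the configuration is retained.

Step 13
Reactants: 16 (2Z,6E)‑2‑[(1R)‑1‑acetoxybutyl]‑3,6‑dibromo‑7‑butyl‑1,8‑bis[(tert‑butyldimethylsilyl)oxy]octa‑2,6‑dien‑4‑yne; 17 trichloroacetyl chloride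
Product: 19 3‑[(1Z,3R)‑3‑acetoxy‑1‑bromo‑2‑{[(tert‑butyldimethylsilyl)oxy]methyl}hex‑1‑en‑1‑yl]‑2‑[(1E)‑1‑bromo‑2‑{[(tert‑butyldimethylsilyl)oxy]methyl}hex‑1‑en‑1‑yl]‑4,4‑dichlorocyclobut‑2‑en‑1‑one, via dichloroketene 18 (not isolated)
Conditions: Zn–Cu couple, POCl3, Et2O, slow addition of 17, rt → 35 °C
Reagents that add atoms: none
Why: Zinc of the Zn–Cu couple reduces 17 to dichloroketene 18, whose electrophilic central carbon is attacked by the π bond of the central alkyne in an asynchronous, orthogonal cycloaddition: the ketene carbonyl carbon bonds to one alkyne carbon, vinyl‑cation character develops at the other, and that carbon collapses onto the CCl2 carbon. The closest known reaction type is the dichloroketene–alkyne (2+2) cycloaddition to 4,4‑dichlorocyclobutenones under zinc–copper/POCl3 conditions, which accepts dialkyl‑, diaryl‑ and enyne‑type alkynes. Ring C is closed by cycloaddition: both ring bonds, C5A–C6A and C5B–C6B, form in the one intermolecular event and no other ring size is possible. No stereocentre is formed, since C5A and C5B become the ring alkene and C6A and C6B a carbonyl and a CCl2 carbon; ring stereochemistry is set in steps 15, 16, 19 and 20. The step needs chemoselectivity for the alkyne over the two alkenes and the oxygen functions: the alkenes are tetrasubstituted, hindered and carry bromine, the acetate is not nucleophilic, and the bulky silyl ethers, with POCl3 to tie up ZnCl2, should resist acylation and Bellus–Claisen‑type capture. Keeping C2A and C2B at the alcohol oxidation level leaves the cross‑conjugated alkyne as electron‑rich as the vinyl bromines allow. The orientation of the ketene is not controlled and need not be, because both orientations lead to the same dione in step 14.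

Step 14
Reactants: 19 3‑[(1Z,3R)‑3‑acetoxy‑1‑bromo‑2‑{[(tert‑butyldimethylsilyl)oxy]methyl}hex‑1‑en‑1‑yl]‑2‑[(1E)‑1‑bromo‑2‑{[(tert‑butyldimethylsilyl)oxy]methyl}hex‑1‑en‑1‑yl]‑4,4‑dichlorocyclobut‑2‑en‑1‑one
Product: 20 3‑[(1Z,3R)‑3‑acetoxy‑1‑bromo‑2‑{[(tert‑butyldimethylsilyl)oxy]methyl}hex‑1‑en‑1‑yl]‑4‑[(1E)‑1‑bromo‑2‑{[(tert‑butyldimethylsilyl)oxy]methyl}hex‑1‑en‑1‑yl]cyclobut‑3‑ene‑1,2‑dione
Conditions: AgOTf (2.2 equiv), NaHCO3, acetone–H2O, 0 °C → rt, dark
Reagents that add atoms: water, O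
Why: Hydrolysis of a 4,4‑dichlorocyclobutenone to the cyclobutene‑1,2‑dione, here assisted by silver: chloride abstraction gives a chlorocyclobutenyl cation stabilised by the alkenyl arms, water adds and HCl is lost. Bicarbonate buffering spares the silyl ethers and the acetate.

Step 15
Reactants: 20 3‑[(1Z,3R)‑3‑acetoxy‑1‑bromo‑2‑{[(tert‑butyldimethylsilyl)oxy]methyl}hex‑1‑en‑1‑yl]‑4‑[(1E)‑1‑bromo‑2‑{[(tert‑butyldimethylsilyl)oxy]methyl}hex‑1‑en‑1‑yl]cyclobut‑3‑ene‑1,2‑dione
Product: 21 (1S,2S)‑3‑[(1Z,3R)‑3‑acetoxy‑1‑bromo‑2‑{[(tert‑butyldimethylsilyl)oxy]methyl}hex‑1‑en‑1‑yl]‑4‑[(1E)‑1‑bromo‑2‑{[(tert‑butyldimethylsilyl)oxy]methyl}hex‑1‑en‑1‑yl]cyclobut‑3‑ene‑1,2‑diol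
Conditions: (S)‑Me‑CBS [(3aS)‑1‑methyl‑3,3‑diphenyltetrahydro‑1H,3H‑pyrrolo[1,2‑c][1,3,2]oxazaborole] (0.5 equiv), catecholborane (3 equiv), toluene–CH2Cl2, −78 → −40 °C
Reagents that add atoms: none
Why: Corey–Bakshi–Shibata reduction of both carbonyls: each sees the alkenyl‑bearing ring carbon as the large group and the neighbouring carbonyl carbon as the small one, and the two environments are mirror‑related, so one catalyst should attack opposite ring faces at C6A and C6B and give the trans‑diol. On this model the (S)‑catalyst gives the (S,S)‑diol (the antipodal catalyst would be used if the large/small roles prove reversed).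

Step 16
Reactants: 21 (1S,2S)‑3‑[(1Z,3R)‑3‑acetoxy‑1‑bromo‑2‑{[(tert‑butyldimethylsilyl)oxy]methyl}hex‑1‑en‑1‑yl]‑4‑[(1E)‑1‑bromo‑2‑{[(tert‑butyldimethylsilyl)oxy]methyl}hex‑1‑en‑1‑yl]cyclobut‑3‑ene‑1,2‑diol
Product: 22 (3R,4R)‑3,4‑dibromo‑1‑[(1E)‑1‑bromo‑2‑{[(tert‑butyldimethylsilyl)oxy]methyl}hex‑1‑en‑1‑yl]‑2‑[(1Z,3R)‑3‑acetoxy‑1‑bromo‑2‑{[(tert‑butyldimethylsilyl)oxy]methyl}hex‑1‑en‑1‑yl]cyclobut‑1‑ene
Conditions: CBr4 (2.5 equiv), PPh3 (2.5 equiv), CH2Cl2, −20 → 0 °C
Reagents that add atoms: carbon tetrabromide, BrC(Br)(Br)Br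
Why: Appel reaction: each alkoxyphosphonium is displaced by bromide with inversion, so the (S,S)‑diol gives the (R,R)‑trans‑dibromide. After the first inversion the bromine is cis to the remaining leaving group and cannot participate, so the second displacement is also a direct SN2.

Step 17
Reactants: 22 (3R,4R)‑3,4‑dibromo‑1‑[(1E)‑1‑bromo‑2‑{[(tert‑butyldimethylsilyl)oxy]methyl}hex‑1‑en‑1‑yl]‑2‑[(1Z,3R)‑3‑acetoxy‑1‑bromo‑2‑{[(tert‑butyldimethylsilyl)oxy]methyl}hex‑1‑en‑1‑yl]cyclobut‑1‑ene
Product: 23 (3R,4R)‑3,4‑dibromo‑1‑[(1E)‑1‑bromo‑2‑(hydroxymethyl)hex‑1‑en‑1‑yl]‑2‑[(1Z,3R)‑3‑acetoxy‑1‑bromo‑2‑(hydroxymethyl)hex‑1‑en‑1‑yl]cyclobut‑1‑ene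
Conditions: aq. HF (48%), MeCN, 0 °C
Reagents that add atoms: none
Why: Acidic fluoride desilylation of primary silyl ethers; no amine or basic fluoride is present, so the allylic bromides and the acetate should survive.

Step 18
Reactants: 23 (3R,4R)‑3,4‑dibromo‑1‑[(1E)‑1‑bromo‑2‑(hydroxymethyl)hex‑1‑en‑1‑yl]‑2‑[(1Z,3R)‑3‑acetoxy‑1‑bromo‑2‑(hydroxymethyl)hex‑1‑en‑1‑yl]cyclobut‑1‑ene
Product: 25 (3R,4R)‑3,4‑dibromo‑1‑[(1E)‑1‑bromo‑2‑carboxyhex‑1‑en‑1‑yl]‑2‑[(1E,3R)‑3‑acetoxy‑1‑bromo‑2‑carboxyhex‑1‑en‑1‑yl]cyclobut‑1‑ene, via dialdehyde 24 (not isolated)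
Conditions: Dess–Martin periodinane, CH2Cl2, 0 °C; then NaClO2, NaH2PO4, 2‑methylbut‑2‑ene, t‑BuOH–H2O, 0 °C
Reagents that add atoms: sodium chlorite, [Na+].[O-]Cl=O
Why: Dess–Martin oxidation of the two primary allylic alcohols, then Pinnick oxidation of the crude enals: both are near‑neutral and non‑nucleophilic, so the allylic bromides, the ring alkene (protected by the hypochlorite scavenger) and the alkene geometry should be preserved.

Step 19
Reactants: 25 (3R,4R)‑3,4‑dibromo‑1‑[(1E)‑1‑bromo‑2‑carboxyhex‑1‑en‑1‑yl]‑2‑[(1E,3R)‑3‑acetoxy‑1‑bromo‑2‑carboxyhex‑1‑en‑1‑yl]cyclobut‑1‑ene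
Product: 26 (2E)‑2‑[(1R)‑1‑acetoxybutyl]‑3‑bromo‑3‑[(3S,4S)‑3,8‑dibromo‑7‑butyl‑6‑oxo‑5‑oxaspiro[3.4]octa‑1,7‑dien‑1‑yl]prop‑2‑enoic acid
Conditions: Ag2CO3 (0.55 equiv), MeCN, −20 → 0 °C, dark
Reagents that add atoms: none
Why: Silver‑assisted intramolecular allylic substitution by a carboxylate: loss of the C6B bromide gives a cyclobutenyl cation over C6B–C5B–C5A, and the arm A carboxyl closes 5‑exo on the tertiary terminus C5A from the face anti to the bromine on C6A, which sets C5A and moves the double bond to C5B=C6B. The arm A side is expected to react first because its terminus bears the more electron‑rich alkenyl group; closure of the other carboxyl first would converge on 27 in step 20 because the two bromides are related by the pseudo‑C2 axis.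

Step 20
Reactants: 26 (2E)‑2‑[(1R)‑1‑acetoxybutyl]‑3‑bromo‑3‑[(3S,4S)‑3,8‑dibromo‑7‑butyl‑6‑oxo‑5‑oxaspiro[3.4]octa‑1,7‑dien‑1‑yl]prop‑2‑enoic acid
Product: 27 (1R)‑1‑[(5S,6S,11R,12R)‑4,10,11,12‑tetrabromo‑3‑butyl‑2,8‑dioxo‑1,7‑dioxadispiro[4.0.4.2]dodeca‑3,9‑dien‑9‑yl]butyl acetate
Conditions: NBS (1.1 equiv), MeCN, 0 °C, dark
Reagents that add atoms: N‑bromosuccinimide, O=C1CCC(=O)N1Br
Why: Bromolactonisation: the bromonium ion forms on the face of C5B=C6B that carries only H on C6A and O1A on C5A (anti to the C6A bromine), and the arm B carboxyl opens it at the tertiary carbon C5B in a 5‑exo anti addition. This places Br on C6B anti to O1B and anti to Br on C6A, and O1B anti to O1A, which is the target configuration.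

## Compound list

1 | 3,4‑dibromofuran‑2(5H)‑one | O=C1OCC(Br)=C1Br | starting material
2 | butanal | CCCC=O | starting material
3 | (±)‑3‑bromo‑4‑(1‑hydroxybutyl)furan‑2(5H)‑one | CCCC(O)C1=C(Br)C(=O)OC1 | intermediate
4 | 3‑bromo‑4‑butanoylfuran‑2(5H)‑one | CCCC(=O)C1=C(Br)C(=O)OC1 | intermediate
5 | 3‑bromo‑4‑[(1R)‑1‑hydroxybutyl]furan‑2(5H)‑one | CCC[C@@H](O)C1=C(Br)C(=O)OC1 | intermediate
6 | 3‑bromo‑4‑[(1R)‑1‑hydroxybutyl]‑2,5‑dihydrofuran‑2‑ol (both anomers) | CCC[C@@H](O)C1=C(Br)C(O)OC1 | intermediate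
7 | (2Z)‑3‑bromo‑2‑[(1R)‑1‑hydroxybutyl]pent‑2‑en‑4‑yn‑1‑ol (ethynyl cis to CH2OH) | C#C/C(Br)=C(\CO)[C@@H](CCC)O | intermediate
8 | 1‑hydroxyhexan‑2‑one | CCCCC(=O)CO | starting material
9 | 1‑(methoxymethoxy)hexan‑2‑one | CCCCC(=O)COCOC | intermediate
10 | 1,1‑dibromo‑2‑[(methoxymethoxy)methyl]hex‑1‑ene | CCCCC(COCOC)=C(Br)Br | intermediate
11 | [(1E)‑1‑bromo‑2‑[(methoxymethoxy)methyl]hex‑1‑en‑1‑yl]lithium (Li cis to CH2OMOM) | CCCC/C(COCOC)=C(\Br)[Li] | intermediate
12 | (1Z)‑1‑bromo‑1‑iodo‑2‑[(methoxymethoxy)methyl]hex‑1‑ene (I cis to CH2OMOM) | CCCC/C(COCOC)=C(\Br)I | intermediate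
13 | (2Z,6E)‑3,6‑dibromo‑7‑butyl‑2‑[(1R)‑1‑hydroxybutyl]‑8‑(methoxymethoxy)octa‑2,6‑dien‑4‑yn‑1‑ol | CCCC/C(COCOC)=C(\Br)C#C/C(Br)=C(\CO)[C@@H](CCC)O | intermediate
14 | (2Z,6E)‑3,6‑dibromo‑7‑butyl‑2‑[(1R)‑1‑hydroxybutyl]octa‑2,6‑dien‑4‑yne‑1,8‑diol | CCCC/C(CO)=C(\Br)C#C/C(Br)=C(\CO)[C@@H](CCC)O | intermediate
15 | (2Z,6E)‑3,6‑dibromo‑7‑butyl‑1,8‑bis[(tert‑butyldimethylsilyl)oxy]‑2‑[(1R)‑1‑hydroxybutyl]octa‑2,6‑dien‑4‑yne | CCCC/C(CO[Si](C)(C)C(C)(C)C)=C(\Br)C#C/C(Br)=C(\CO[Si](C)(C)C(C)(C)C)[C@@H](CCC)O | intermediate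
16 | (2Z,6E)‑2‑[(1R)‑1‑acetoxybutyl]‑3,6‑dibromo‑7‑butyl‑1,8‑bis[(tert‑butyldimethylsilyl)oxy]octa‑2,6‑dien‑4‑yne | CCCC/C(CO[Si](C)(C)C(C)(C)C)=C(\Br)C#C/C(Br)=C(\CO[Si](C)(C)C(C)(C)C)[C@@H](CCC)OC(C)=O | intermediate
17 | trichloroacetyl chloride | ClC(Cl)(Cl)C(Cl)=O | starting material
18 | dichloroketene | O=C=C(Cl)Cl | intermediate
19 | 3‑[(1Z,3R)‑3‑acetoxy‑1‑bromo‑2‑{[(tert‑butyldimethylsilyl)oxy]methyl}hex‑1‑en‑1‑yl]‑2‑[(1E)‑1‑bromo‑2‑{[(tert‑butyldimethylsilyl)oxy]methyl}hex‑1‑en‑1‑yl]‑4,4‑dichlorocyclobut‑2‑en‑1‑one | O=C1C(Cl)(Cl)C(/C(Br)=C(\CO[Si](C)(C)C(C)(C)C)[C@@H](CCC)OC(C)=O)=C1/C(Br)=C(/CCCC)CO[Si](C)(C)C(C)(C)C | intermediate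
20 | 3‑[(1Z,3R)‑3‑acetoxy‑1‑bromo‑2‑{[(tert‑butyldimethylsilyl)oxy]methyl}hex‑1‑en‑1‑yl]‑4‑[(1E)‑1‑bromo‑2‑{[(tert‑butyldimethylsilyl)oxy]methyl}hex‑1‑en‑1‑yl]cyclobut‑3‑ene‑1,2‑dione | O=C1C(=O)C(/C(Br)=C(\CO[Si](C)(C)C(C)(C)C)[C@@H](CCC)OC(C)=O)=C1/C(Br)=C(/CCCC)CO[Si](C)(C)C(C)(C)C | intermediate
21 | (1S,2S)‑3‑[(1Z,3R)‑3‑acetoxy‑1‑bromo‑2‑{[(tert‑butyldimethylsilyl)oxy]methyl}hex‑1‑en‑1‑yl]‑4‑[(1E)‑1‑bromo‑2‑{[(tert‑butyldimethylsilyl)oxy]methyl}hex‑1‑en‑1‑yl]cyclobut‑3‑ene‑1,2‑diol (trans) | O[C@@H]1[C@@H](O)C(/C(Br)=C(\CO[Si](C)(C)C(C)(C)C)[C@@H](CCC)OC(C)=O)=C1/C(Br)=C(/CCCC)CO[Si](C)(C)C(C)(C)C | intermediate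
22 | (3R,4R)‑3,4‑dibromo‑1‑[(1E)‑1‑bromo‑2‑{[(tert‑butyldimethylsilyl)oxy]methyl}hex‑1‑en‑1‑yl]‑2‑[(1Z,3R)‑3‑acetoxy‑1‑bromo‑2‑{[(tert‑butyldimethylsilyl)oxy]methyl}hex‑1‑en‑1‑yl]cyclobut‑1‑ene (trans) | Br[C@H]1[C@H](Br)C(/C(Br)=C(\CO[Si](C)(C)C(C)(C)C)[C@@H](CCC)OC(C)=O)=C1/C(Br)=C(/CCCC)CO[Si](C)(C)C(C)(C)C | intermediate
23 | (3R,4R)‑3,4‑dibromo‑1‑[(1E)‑1‑bromo‑2‑(hydroxymethyl)hex‑1‑en‑1‑yl]‑2‑[(1Z,3R)‑3‑acetoxy‑1‑bromo‑2‑(hydroxymethyl)hex‑1‑en‑1‑yl]cyclobut‑1‑ene | Br[C@H]1[C@H](Br)C(/C(Br)=C(\CO)[C@@H](CCC)OC(C)=O)=C1/C(Br)=C(/CCCC)CO | intermediate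
24 | (3R,4R)‑3,4‑dibromo‑1‑[(1E)‑1‑bromo‑2‑formylhex‑1‑en‑1‑yl]‑2‑[(1E,3R)‑3‑acetoxy‑1‑bromo‑2‑formylhex‑1‑en‑1‑yl]cyclobut‑1‑ene | Br[C@H]1[C@H](Br)C(/C(Br)=C(\C=O)[C@@H](CCC)OC(C)=O)=C1/C(Br)=C(/CCCC)C=O | intermediate
25 | (3R,4R)‑3,4‑dibromo‑1‑[(1E)‑1‑bromo‑2‑carboxyhex‑1‑en‑1‑yl]‑2‑[(1E,3R)‑3‑acetoxy‑1‑bromo‑2‑carboxyhex‑1‑en‑1‑yl]cyclobut‑1‑ene (each CO2H cis to the ring carbon) | Br[C@H]1[C@H](Br)C(/C(Br)=C(\C(=O)O)[C@@H](CCC)OC(C)=O)=C1/C(Br)=C(/CCCC)C(=O)O | intermediate
26 | (2E)‑2‑[(1R)‑1‑acetoxybutyl]‑3‑bromo‑3‑[(3S,4S)‑3,8‑dibromo‑7‑butyl‑6‑oxo‑5‑oxaspiro[3.4]octa‑1,7‑dien‑1‑yl]prop‑2‑enoic acid | CCCCC1=C(Br)[C@@]2(OC1=O)[C@@H](Br)C=C2/C(Br)=C(\C(=O)O)[C@@H](CCC)OC(C)=O | intermediate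
27 | (1R)‑1‑[(5S,6S,11R,12R)‑4,10,11,12‑tetrabromo‑3‑butyl‑2,8‑dioxo‑1,7‑dioxadispiro[4.0.4.2]dodeca‑3,9‑dien‑9‑yl]butyl acetate | CCCCC1=C(Br)[C@@]2(OC1=O)[C@@H](Br)[C@H](Br)[C@@]21OC(=O)C([C@@H](CCC)OC(C)=O)=C1Br | target

## Step count and risks

Total: 20 steps. Longest linear sequence: 17 steps (steps 1–5 and 9–20); steps 6–8 form the second branch.

Least certain steps:

Step 13 (key step). The cycloaddition may be too slow at an alkyne that is hindered on both sides and deactivated by two vinyl bromines; ketene oligomerisation and Lewis‑acid cleavage or acylation of the silyl ethers would then take over. Fallback: from 16, double carbonylation of the alkyne with the iron carbonyl hydride reagent made from Fe(CO)5, NaBH4 and AcOH in THF, followed by oxidative release with CuCl2·2H2O in the same flask. This known alkyne‑to‑cyclobutenedione conversion makes no new isolated compound (F0) and comes back to the route at 20.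

Step 14. Ionisation of the gem‑dichloride is slowed by the adjacent carbonyl, so allylic migration of chloride, attack of water at the ring carbonyl with ring cleavage, or loss of silyl groups may outrun hydrolysis. Fallback: from 19, reduce the ketone first (amounts, solvent and temperature as in step 15) with catecholborane and the Me‑CBS enantiomer that delivers the (1S)‑3‑[(1Z,3R)‑3‑acetoxy‑1‑bromo‑2‑{[(tert‑butyldimethylsilyl)oxy]methyl}hex‑1‑en‑1‑yl]‑2‑[(1E)‑1‑bromo‑2‑{[(tert‑butyldimethylsilyl)oxy]methyl}hex‑1‑en‑1‑yl]‑4,4‑dichlorocyclobut‑2‑en‑1‑ol F1. Its gem‑dichloride is now allylic only and should hydrolyse readily with AgOTf/NaHCO3 in wet acetone to the (4S)‑4‑hydroxycyclobut‑2‑en‑1‑one F2. A second oxazaborolidine reduction comes back at 21.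

Step 16. The activated cyclobutenol can ionise to a cyclobutenyl cation stabilised by both alkenyl arms; bromide return at either face would erode the trans relationship and the absolute sense that step 15 installed. Fallback: from 20, give up catalyst and inversion control. Reduce with NaBH4/CeCl3·7H2O (Luche) to the ring‑stereoisomeric diol mixture F3, brominate with CBr4/PPh3 and equilibrate with LiBr in acetone to the more stable trans‑dibromides. Because of C1′ these are diastereomers, 22 and its (3S,4S) isomer F4, and are separated by chromatography. The route is rejoined at 22 at the cost of half the material.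

Step 19. A second ionisation of the remaining allylic bromide would give double spirolactonisation without the ring bromine; closure through the six‑membered mode at the secondary terminus is also possible. Fallback: reverse the order of the two oxygenations from 25. NBS bromolactonisation across the tetrasubstituted C5A=C5B bond gives the ring A spirolactone F5 (C5A as in 27, tertiary bromide on C5B anti to O1A, both ring CHBr centres untouched, arm B acid free). Ag2CO3 then replaces the tertiary bromide by the arm B carboxyl through the C5B cation, with entry anti to O1A and to the C6B bromine. This comes back at 27.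

Step 5. The lactol may dehydrate to a furan, or its open hydroxy‑enal form may lose its geometry by reversible conjugate addition of methoxide before homologation. Fallback: from 5, open the lactone with Me(MeO)NH·HCl/AlMe3 to the (2Z,4R)‑2‑bromo‑4‑hydroxy‑3‑(hydroxymethyl)‑N‑methoxy‑N‑methylhept‑2‑enamide F6 and silylate both hydroxyls (TBSOTf, 2,6‑lutidine) to the bis‑silyl amide F7. Reduction with iBu2AlH gives the (2Z,4R)‑enal F8, which cannot cyclise. Homologation with the Ohira–Bestmann reagent gives the bis‑silyl enyne F9, and Bu4NF comes back at 7.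

Further compounds

F0 | step 13 | none | none
F1 | step 14 | (1S)‑3‑[(1Z,3R)‑3‑acetoxy‑1‑bromo‑2‑{[(tert‑butyldimethylsilyl)oxy]methyl}hex‑1‑en‑1‑yl]‑2‑[(1E)‑1‑bromo‑2‑{[(tert‑butyldimethylsilyl)oxy]methyl}hex‑1‑en‑1‑yl]‑4,4‑dichlorocyclobut‑2‑en‑1‑ol | O[C@@H]1C(Cl)(Cl)C(/C(Br)=C(\CO[Si](C)(C)C(C)(C)C)[C@@H](CCC)OC(C)=O)=C1/C(Br)=C(/CCCC)CO[Si](C)(C)C(C)(C)C
F2 | step 14 | (4S)‑2‑[(1Z,3R)‑3‑acetoxy‑1‑bromo‑2‑{[(tert‑butyldimethylsilyl)oxy]methyl}hex‑1‑en‑1‑yl]‑3‑[(1E)‑1‑bromo‑2‑{[(tert‑butyldimethylsilyl)oxy]methyl}hex‑1‑en‑1‑yl]‑4‑hydroxycyclobut‑2‑en‑1‑one | O[C@@H]1C(=O)C(/C(Br)=C(\CO[Si](C)(C)C(C)(C)C)[C@@H](CCC)OC(C)=O)=C1/C(Br)=C(/CCCC)CO[Si](C)(C)C(C)(C)C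
F3 | step 16 | 3‑[(1Z,3R)‑3‑acetoxy‑1‑bromo‑2‑{[(tert‑butyldimethylsilyl)oxy]methyl}hex‑1‑en‑1‑yl]‑4‑[(1E)‑1‑bromo‑2‑{[(tert‑butyldimethylsilyl)oxy]methyl}hex‑1‑en‑1‑yl]cyclobut‑3‑ene‑1,2‑diol (ring carbinols as stereoisomer mixture) | OC1C(O)C(/C(Br)=C(\CO[Si](C)(C)C(C)(C)C)[C@@H](CCC)OC(C)=O)=C1/C(Br)=C(/CCCC)CO[Si](C)(C)C(C)(C)C
F4 | step 16 | (3S,4S)‑3,4‑dibromo‑1‑[(1E)‑1‑bromo‑2‑{[(tert‑butyldimethylsilyl)oxy]methyl}hex‑1‑en‑1‑yl]‑2‑[(1Z,3R)‑3‑acetoxy‑1‑bromo‑2‑{[(tert‑butyldimethylsilyl)oxy]methyl}hex‑1‑en‑1‑yl]cyclobut‑1‑ene | Br[C@@H]1[C@@H](Br)C(/C(Br)=C(\CO[Si](C)(C)C(C)(C)C)[C@@H](CCC)OC(C)=O)=C1/C(Br)=C(/CCCC)CO[Si](C)(C)C(C)(C)C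
F5 | step 19 | (2E)‑2‑[(1R)‑1‑acetoxybutyl]‑3‑bromo‑3‑[1,2,3,8‑tetrabromo‑7‑butyl‑6‑oxo‑5‑oxaspiro[3.4]oct‑7‑en‑1‑yl]prop‑2‑enoic acid (spiro carbon S as in 27; tertiary Br anti to the lactone oxygen; the two CHBr centres as in 25) | CCCCC1=C(Br)[C@@]2(OC1=O)[C@@H](Br)[C@H](Br)[C@]2(Br)/C(Br)=C(\C(=O)O)[C@@H](CCC)OC(C)=O
F6 | step 5 | (2Z,4R)‑2‑bromo‑4‑hydroxy‑3‑(hydroxymethyl)‑N‑methoxy‑N‑methylhept‑2‑enamide | CCC[C@@H](O)/C(CO)=C(\Br)C(=O)N(C)OC
F7 | step 5 | (2Z,4R)‑2‑bromo‑4‑[(tert‑butyldimethylsilyl)oxy]‑3‑{[(tert‑butyldimethylsilyl)oxy]methyl}‑N‑methoxy‑N‑methylhept‑2‑enamide | CCC[C@@H](O[Si](C)(C)C(C)(C)C)/C(CO[Si](C)(C)C(C)(C)C)=C(\Br)C(=O)N(C)OC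
F8 | step 5 | (2Z,4R)‑2‑bromo‑4‑[(tert‑butyldimethylsilyl)oxy]‑3‑{[(tert‑butyldimethylsilyl)oxy]methyl}hept‑2‑enal | CCC[C@@H](O[Si](C)(C)C(C)(C)C)/C(CO[Si](C)(C)C(C)(C)C)=C(\Br)C=O
F9 | step 5 | (2Z)‑3‑bromo‑1‑[(tert‑butyldimethylsilyl)oxy]‑2‑{(1R)‑1‑[(tert‑butyldimethylsilyl)oxy]butyl}pent‑2‑en‑4‑yne | C#C/C(Br)=C(\CO[Si](C)(C)C(C)(C)C)[C@@H](CCC)O[Si](C)(C)C(C)(C)C
A1 | alternative 1 | trans‑1‑(hex‑1‑yn‑1‑yl)‑2‑{(3R)‑3‑[(tert‑butyldimethylsilyl)oxy]hex‑1‑yn‑1‑yl}‑3,4‑bis(tributylstannyl)cyclobut‑3‑ene‑1,2‑diol | CCCCC#C[C@@]1(O)C([Sn](CCCC)(CCCC)CCCC)=C([Sn](CCCC)(CCCC)CCCC)[C@]1(O)C#C[C@@H](CCC)O[Si](C)(C)C(C)(C)C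
A2 | alternative 1 | 3,4‑bis(tributylstannyl)cyclobut‑3‑ene‑1,2‑dione | CCCC[Sn](CCCC)(CCCC)C1=C([Sn](CCCC)(CCCC)CCCC)C(=O)C1=O
A3 | alternative 1 | hex‑1‑yn‑1‑yllithium | [Li]C#CCCCC
A4 | alternative 1 | {(3R)‑3‑[(tert‑butyldimethylsilyl)oxy]hex‑1‑yn‑1‑yl}lithium | [Li]C#C[C@@H](CCC)O[Si](C)(C)C(C)(C)C
A5 | alternative 2 | deacetyl target (C1′ alcohol) | CCCCC1=C(Br)[C@@]2(OC1=O)[C@@H](Br)[C@H](Br)[C@@]21OC(=O)C([C@@H](CCC)O)=C1Br
A6 | alternative 2 | methyl 3‑[ring A spirolactone‑dibromocyclobutanol]prop‑2‑ynoate (γ‑hydroxy ynoate with the C5B hydroxyl in the position of O1B) | CCCCC1=C(Br)[C@@]2(OC1=O)[C@@H](Br)[C@H](Br)[C@]2(O)C#CC(=O)OC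
A7 | alternative 3 | 1‑(hex‑1‑yn‑1‑yl)‑4‑[(tert‑butyldimethylsilyl)oxy]‑2‑oxabicyclo[2.2.0]hex‑5‑en‑3‑one | CCCCC#C[C@]12OC(=O)[C@@]1(O[Si](C)(C)C(C)(C)C)C=C2
A8 | alternative 3 | 3‑[(tert‑butyldimethylsilyl)oxy]‑6‑(hex‑1‑yn‑1‑yl)‑2H‑pyran‑2‑one | CCCCC#CC1=CC=C(O[Si](C)(C)C(C)(C)C)C(=O)O1
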